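The oxolane is disconnected at O1–C2. The key step exploits the free 4-hydroxyl of the guaiacyl ring, para to the benzylic carbon C2, and the C5 hydroxyl placed 1,4 to that carbon: DDQ dehydrogenates the phenol to a p-quinone methide, and 5-exo oxa-1,6-addition of the C5 oxygen closes the ring, sets C2 trans to C3 and restores the arene in one operation. The precursor is an acyclic tetraol with a plain benzylic CH2. Its three stereocentres come from one Evans syn-aldol (C4 and the carbinol carbon) and a trans-selective alkylation (C3) on a temporary γ-lactone, which is reduced open before the ring closure.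

Key step: step 8

Remark on locants: the oxolane atoms are O1, C2 (guaiacyl-bearing), C3 (CH2OH-bearing), C4 (bearing the exocyclic carbinol carbon) and C5 (CH2); the same labels are used for these atoms in the acyclic and lactone precursors.

Step 1
Reactants: 1 (4R)-4-benzyl-1,3-oxazolidin-2-one; 2 methyl 4-chloro-4-oxobutanoate
Product: 3 methyl 4-[(4R)-4-benzyl-2-oxo-1,3-oxazolidin-3-yl]-4-oxobutanoate
Conditions: n-BuLi, THF, −78 °C; then 2, −78 to 0 °C
Reagents that add atoms: none
Why: N-acylation of the lithiated Evans oxazolidinone by the acid chloride, which is far more electrophilic than the methyl ester, should give the succinate half-ester imide.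

Step 2
Reactants: 3; 4 3,4-bis(benzyloxy)benzaldehyde
Product: 6 (4R)-4-benzyl-3-{[(2R,3R)-2-[3,4-bis(benzyloxy)phenyl]-5-oxooxolan-3-yl]carbonyl}-1,3-oxazolidin-2-one, via syn-aldol adduct 5 (not isolated)
Conditions: Bu2BOTf, i-Pr2NEt, CH2Cl2, 0 °C; then 4, −78 to 0 °C; H2O2, pH 7 phosphate buffer, MeOH, 0 °C; crude with cat. TsOH, CH2Cl2, rt
Reagents that add atoms: none
Why: the Evans syn-aldol reaction through the (Z)-boron enolate and a Zimmerman–Traxler chair, in which the (4R)-benzyl group blocks one enolate face, sets the carbinol carbon (R) and the future C4 in one event, and the syn aldol hydroxyl then lactonises onto the methyl ester to the 2,3-trans γ-lactone.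

Step 3
Reactants: 6
Product: 7 (2R,3R)-2-[3,4-bis(benzyloxy)phenyl]-5-oxooxolane-3-carboxylic acid
Conditions: LiOH, H2O2, THF/H2O, 0 °C; Na2SO3; HCl to pH 2
Reagents that add atoms: hydrogen peroxide (as LiOOH), OO
Why: hydroperoxide cleaves the exocyclic imide carbonyl selectively (standard removal of the Evans auxiliary) and acidification recloses any lactone opened by hydroxide, so the trans paraconic acid should result with both stereocentres intact.

Step 4
Reactants: 8 4-(hydroxymethyl)-2-methoxyphenol (vanillyl alcohol)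
Product: 9 4-(hydroxymethyl)-2-methoxyphenyl 2,2-dimethylpropanoate
Conditions: PivCl, aq. NaOH, CH2Cl2, 0 °C
Reagents that add atoms: pivaloyl chloride, CC(C)(C)C(=O)Cl
Why: under Schotten–Baumann conditions only the phenoxide is acylated, so the benzylic alcohol stays free.

Step 5
Reactants: 9
Product: 10 4-(bromomethyl)-2-methoxyphenyl 2,2-dimethylpropanoate
Conditions: PBr3, CH2Cl2, 0 °C
Reagents that add atoms: phosphorus tribromide, BrP(Br)Br
Why: the benzylic alcohol is converted to the bromide through its phosphite ester, and the hindered aryl pivalate is inert and tempers the para-oxygen so that the bromide is a stable SN2 electrophile.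

Step 6
Reactants: 7; 10
Product: 11 (2R,3R,4R)-2-[3,4-bis(benzyloxy)phenyl]-4-{[4-(2,2-dimethylpropanoyloxy)-3-methoxyphenyl]methyl}-5-oxooxolane-3-carboxylic acid
Conditions: NaN(SiMe3)2 (2.2 equiv), THF, −78 °C; then 10, −78 to −40 °C; aq. HCl
Reagents that add atoms: none
Why: the carboxylate/lactone-enolate dianion should be benzylated at the lactone α-carbon anti to the neighbouring carboxylate (substrate-controlled alkylation of a paraconic acid dianion), which sets the future C3 and gives the all-trans lactone.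

Step 7
Reactants: 11
Product: 12 (1R,2S,3R)-1-[3,4-bis(benzyloxy)phenyl]-3-[(4-hydroxy-3-methoxyphenyl)methyl]-2-(hydroxymethyl)butane-1,4-diol
Conditions: LiAlH4, THF, 0 °C to reflux; aq. potassium sodium tartrate
Reagents that add atoms: none
Why: hydride reduction opens the temporary lactone, reduces the carboxylic acid and cleaves the aryl pivalate in one operation, which should give the tetraol with the guaiacyl hydroxyl as the only free phenol and the three stereocentres untouched.

Step 8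
Reactants: 12
Product: 14 4-[(2S,3R,4S)-4-{(R)-[3,4-bis(benzyloxy)phenyl](hydroxy)methyl}-3-(hydroxymethyl)oxolan-2-yl]-2-methoxyphenol, via p-quinone methide 13 (not isolated)
Conditions: DDQ (1.0 equiv), CH2Cl2/1,4-dioxane, 0 °C to rt
Reagents that add atoms: none
Why: DDQ takes hydride from the benzylic CH2 para to the free phenol, and loss of the phenolic proton gives p-quinone methide 13, whose exocyclic carbon is the future C2. The primary hydroxyl on the future C5 then adds to that carbon in a 5-exo-trig oxa-1,6-conjugate addition that forms the O1–C2 bond and restores the aromatic ring. The closest known reaction type is the DDQ dehydrogenation of 4-alkylphenols to quinone methides with intramolecular trapping by oxygen, as in the oxidative closure of 1,3-diarylpropanes to flavans and the quinone methide closures that give 2-aryl oxolane lignans. C2 is set by the C3 stereocentre: in the envelope transition state the quinoid ring sits anti to the C3 hydroxymethyl group, which should give the 2,3-trans (2S) ether, also the more stable epimer. The step needs activation of C2 and not of the carbinol carbon, secured because the guaiacyl ring carries the only free phenol and reacts with DDQ far faster than the benzyl-capped catechol carbinol, and it needs attack by the C5 oxygen, secured because the C3 hydroxymethyl could only close an oxetane and the hindered secondary carbinol would have to form a 3,4-cis 2,5-diaryl oxolane. The neutral quinone methide is too weak an electrophile for Friedel–Crafts attack by the benzyloxy arene, so no aryltetralin is expected.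

Step 9
Reactants: 14
Product: 15 4-[(R)-hydroxy{(3S,4R,5S)-5-(4-hydroxy-3-methoxyphenyl)-4-(hydroxymethyl)oxolan-3-yl}methyl]benzene-1,2-diol
Conditions: H2 (1 atm), Pd/C, EtOAc, rt
Reagents that add atoms: none
Why: hydrogenolysis of the two aryl benzyl ethers, which in neutral solvent at ambient pressure is much faster than cleavage of the benzylic carbinol or of the benzylic ring C–O bond, should free the catechol and give the target.

Compound list
1 | (4R)-4-benzyl-1,3-oxazolidin-2-one | O=C1N[C@H](Cc2ccccc2)CO1 | starting material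
2 | methyl 4-chloro-4-oxobutanoate | COC(=O)CCC(=O)Cl | starting material
3 | methyl 4-[(4R)-4-benzyl-2-oxo-1,3-oxazolidin-3-yl]-4-oxobutanoate | COC(=O)CCC(=O)N1[C@H](Cc2ccccc2)COC1=O | intermediate
4 | 3,4-bis(benzyloxy)benzaldehyde | O=Cc1ccc(OCc2ccccc2)c(OCc2ccccc2)c1 | starting material
5 | methyl (3R,4R)-3-{[(4R)-4-benzyl-2-oxo-1,3-oxazolidin-3-yl]carbonyl}-4-[3,4-bis(benzyloxy)phenyl]-4-hydroxybutanoate (syn-aldol adduct, not isolated) | COC(=O)C[C@@H](C(=O)N1[C@H](Cc2ccccc2)COC1=O)[C@@H](O)c1ccc(OCc2ccccc2)c(OCc2ccccc2)c1 | intermediate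
6 | (4R)-4-benzyl-3-{[(2R,3R)-2-[3,4-bis(benzyloxy)phenyl]-5-oxooxolan-3-yl]carbonyl}-1,3-oxazolidin-2-one | O=C1C[C@@H](C(=O)N2[C@H](Cc3ccccc3)COC2=O)[C@H](c2ccc(OCc3ccccc3)c(OCc3ccccc3)c2)O1 | intermediate
7 | (2R,3R)-2-[3,4-bis(benzyloxy)phenyl]-5-oxooxolane-3-carboxylic acid | O=C1C[C@@H](C(=O)O)[C@H](c2ccc(OCc3ccccc3)c(OCc3ccccc3)c2)O1 | intermediate
8 | 4-(hydroxymethyl)-2-methoxyphenol (vanillyl alcohol) | COc1cc(CO)ccc1O | starting material
9 | 4-(hydroxymethyl)-2-methoxyphenyl 2,2-dimethylpropanoate | COc1cc(CO)ccc1OC(=O)C(C)(C)C | intermediate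
10 | 4-(bromomethyl)-2-methoxyphenyl 2,2-dimethylpropanoate | COc1cc(CBr)ccc1OC(=O)C(C)(C)C | intermediate
11 | (2R,3R,4R)-2-[3,4-bis(benzyloxy)phenyl]-4-{[4-(2,2-dimethylpropanoyloxy)-3-methoxyphenyl]methyl}-5-oxooxolane-3-carboxylic acid (all-trans) | O=C1[C@H](Cc2ccc(OC(=O)C(C)(C)C)c(OC)c2)[C@@H](C(=O)O)[C@H](c2ccc(OCc3ccccc3)c(OCc3ccccc3)c2)O1 | intermediate
12 | (1R,2S,3R)-1-[3,4-bis(benzyloxy)phenyl]-3-[(4-hydroxy-3-methoxyphenyl)methyl]-2-(hydroxymethyl)butane-1,4-diol | OC[C@H](Cc1ccc(O)c(OC)c1)[C@@H](CO)[C@@H](O)c1ccc(OCc2ccccc2)c(OCc2ccccc2)c1 | intermediate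
13 | 4-{(2R,3S,4R)-4-[3,4-bis(benzyloxy)phenyl]-4-hydroxy-2,3-bis(hydroxymethyl)butylidene}-2-methoxycyclohexa-2,5-dien-1-one (p-quinone methide, not isolated) | OC[C@H](C=C1C=CC(=O)C(OC)=C1)[C@@H](CO)[C@@H](O)c1ccc(OCc2ccccc2)c(OCc2ccccc2)c1 | intermediate
14 | 4-[(2S,3R,4S)-4-{(R)-[3,4-bis(benzyloxy)phenyl](hydroxy)methyl}-3-(hydroxymethyl)oxolan-2-yl]-2-methoxyphenol | COc1cc([C@H]2OC[C@@H]([C@@H](O)c3ccc(OCc4ccccc4)c(OCc4ccccc4)c3)[C@@H]2CO)ccc1O | intermediate
15 | 4-[(R)-hydroxy{(3S,4R,5S)-5-(4-hydroxy-3-methoxyphenyl)-4-(hydroxymethyl)oxolan-3-yl}methyl]benzene-1,2-diol | COc1cc([C@H]2OC[C@@H]([C@@H](O)c3ccc(O)c(O)c3)[C@@H]2CO)ccc1O | target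

Total step count: 9 (steps 4 and 5 prepare the benzylic bromide 10).
Longest linear sequence: 7 (steps 1, 2, 3, 6, 7, 8, 9).

Steps most likely to fail

Step 8 (key step). What may go wrong: further dehydrogenation of the product phenol at C2–H by DDQ, tautomerisation of the quinone methide to the styrene with loss of the C3 stereocentre, or closure through the carbinol hydroxyl. Fallback, from 7 and back at 14: the C2 oxygen is brought in by aldol addition instead of C–H oxidation. The dianion of 7 (NaN(SiMe3)2, THF, −78 °C) is added to 4-formyl-2-methoxyphenyl 2,2-dimethylpropanoate F1 (made by pivaloylation of vanillin), which should give the all-trans aldol lactone acid F2 as a mixture of carbinol epimers. LiAlH4 should reduce it to the pentol F3, in which only the guaiacyl benzylic alcohol is phenolic. Brief warming in a weakly acidic buffer (AcOH/NaOAc, aqueous 1,4-dioxane) should dehydrate only this phenolic benzylic alcohol; both epimers pass through the same quinone methide 13, which closes to 14.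

Step 6. What may go wrong: incomplete dianion formation, O-benzylation of the carboxylate, or acyl transfer from the aryl pivalate to the enolate. Fallback, from 7 and back at 12: the acid is reduced first and a simple lactone monoenolate is alkylated. BH3·SMe2 (THF, 0 °C) should reduce the carboxylic acid of 7 selectively to (4S,5R)-5-[3,4-bis(benzyloxy)phenyl]-4-(hydroxymethyl)oxolan-2-one F4. Silylation (t-BuMe2SiCl, imidazole, DMF) gives the silyl ether F5. LiN(SiMe3)2 (THF, −78 °C) followed by 10 should give the trans-benzylated lactone F6. LiAlH4 opens the lactone and removes the pivalate to give the silyl-protected triol F7, and Bu4NF (THF) frees the C5 hydroxyl to give 12.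

Step 9. What may go wrong: over-reduction, that is hydrogenolysis of the benzylic carbinol or of the C2–O1 bond once the phenols are free. Fallback, from 3 and back at 15: the catechol is carried as silyl ethers and freed with fluoride instead of hydrogen. 3,4-Bis(triisopropylsilyloxy)benzaldehyde F8 (from 3,4-dihydroxybenzaldehyde, i-Pr3SiCl, imidazole) replaces 4 and is taken through the operations of steps 2, 3, 6, 7 and 8. These should give in turn the syn-aldol adduct F9 (not isolated), the lactone imide F10, the acid F11, the benzylated acid F12 (with 10), the tetraol F13, the quinone methide F14 (not isolated) and the oxolane F15. Et3N·3HF in THF then removes both silyl ethers to give 15.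

Further compounds
F1 | step 8 | 4-formyl-2-methoxyphenyl 2,2-dimethylpropanoate | COc1cc(C=O)ccc1OC(=O)C(C)(C)C
F2 | step 8 | (2R,3R,4S)-2-[3,4-bis(benzyloxy)phenyl]-4-{hydroxy[4-(2,2-dimethylpropanoyloxy)-3-methoxyphenyl]methyl}-5-oxooxolane-3-carboxylic acid (all-trans ring, both carbinol epimers) | O=C1[C@H](C(O)c2ccc(OC(=O)C(C)(C)C)c(OC)c2)[C@@H](C(=O)O)[C@H](c2ccc(OCc3ccccc3)c(OCc3ccccc3)c2)O1
F3 | step 8 | (1R,2S,3R)-1-[3,4-bis(benzyloxy)phenyl]-4-(4-hydroxy-3-methoxyphenyl)-2,3-bis(hydroxymethyl)butane-1,4-diol (both C4 epimers) | OC[C@H](C(O)c1ccc(O)c(OC)c1)[C@@H](CO)[C@@H](O)c1ccc(OCc2ccccc2)c(OCc2ccccc2)c1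
F4 | step 6 | (4S,5R)-5-[3,4-bis(benzyloxy)phenyl]-4-(hydroxymethyl)oxolan-2-one | O=C1C[C@@H](CO)[C@H](c2ccc(OCc3ccccc3)c(OCc3ccccc3)c2)O1
F5 | step 6 | (4S,5R)-5-[3,4-bis(benzyloxy)phenyl]-4-{[tert-butyl(dimethyl)silyl]oxymethyl}oxolan-2-one | O=C1C[C@@H](CO[Si](C)(C)C(C)(C)C)[C@H](c2ccc(OCc3ccccc3)c(OCc3ccccc3)c2)O1
F6 | step 6 | 4-{[(3R,4S,5R)-5-[3,4-bis(benzyloxy)phenyl]-4-{[tert-butyl(dimethyl)silyl]oxymethyl}-2-oxooxolan-3-yl]methyl}-2-methoxyphenyl 2,2-dimethylpropanoate | O=C1[C@H](Cc2ccc(OC(=O)C(C)(C)C)c(OC)c2)[C@@H](CO[Si](C)(C)C(C)(C)C)[C@H](c2ccc(OCc3ccccc3)c(OCc3ccccc3)c2)O1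
F7 | step 6 | (1R,2S,3R)-1-[3,4-bis(benzyloxy)phenyl]-2-{[tert-butyl(dimethyl)silyl]oxymethyl}-3-[(4-hydroxy-3-methoxyphenyl)methyl]butane-1,4-diol | OC[C@H](Cc1ccc(O)c(OC)c1)[C@@H](CO[Si](C)(C)C(C)(C)C)[C@@H](O)c1ccc(OCc2ccccc2)c(OCc2ccccc2)c1
F8 | step 9 | 3,4-bis(triisopropylsilyloxy)benzaldehyde | O=Cc1ccc(O[Si](C(C)C)(C(C)C)C(C)C)c(O[Si](C(C)C)(C(C)C)C(C)C)c1
F9 | step 9 | methyl (3R,4R)-3-{[(4R)-4-benzyl-2-oxo-1,3-oxazolidin-3-yl]carbonyl}-4-[3,4-bis(triisopropylsilyloxy)phenyl]-4-hydroxybutanoate (not isolated) | COC(=O)C[C@@H](C(=O)N1[C@H](Cc2ccccc2)COC1=O)[C@@H](O)c1ccc(O[Si](C(C)C)(C(C)C)C(C)C)c(O[Si](C(C)C)(C(C)C)C(C)C)c1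
F10 | step 9 | (4R)-4-benzyl-3-{[(2R,3R)-2-[3,4-bis(triisopropylsilyloxy)phenyl]-5-oxooxolan-3-yl]carbonyl}-1,3-oxazolidin-2-one | O=C1C[C@@H](C(=O)N2[C@H](Cc3ccccc3)COC2=O)[C@H](c2ccc(O[Si](C(C)C)(C(C)C)C(C)C)c(O[Si](C(C)C)(C(C)C)C(C)C)c2)O1
F11 | step 9 | (2R,3R)-2-[3,4-bis(triisopropylsilyloxy)phenyl]-5-oxooxolane-3-carboxylic acid | O=C1C[C@@H](C(=O)O)[C@H](c2ccc(O[Si](C(C)C)(C(C)C)C(C)C)c(O[Si](C(C)C)(C(C)C)C(C)C)c2)O1
F12 | step 9 | (2R,3R,4R)-2-[3,4-bis(triisopropylsilyloxy)phenyl]-4-{[4-(2,2-dimethylpropanoyloxy)-3-methoxyphenyl]methyl}-5-oxooxolane-3-carboxylic acid | O=C1[C@H](Cc2ccc(OC(=O)C(C)(C)C)c(OC)c2)[C@@H](C(=O)O)[C@H](c2ccc(O[Si](C(C)C)(C(C)C)C(C)C)c(O[Si](C(C)C)(C(C)C)C(C)C)c2)O1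
F13 | step 9 | (1R,2S,3R)-1-[3,4-bis(triisopropylsilyloxy)phenyl]-3-[(4-hydroxy-3-methoxyphenyl)methyl]-2-(hydroxymethyl)butane-1,4-diol | OC[C@H](Cc1ccc(O)c(OC)c1)[C@@H](CO)[C@@H](O)c1ccc(O[Si](C(C)C)(C(C)C)C(C)C)c(O[Si](C(C)C)(C(C)C)C(C)C)c1
F14 | step 9 | 4-{(2R,3S,4R)-4-[3,4-bis(triisopropylsilyloxy)phenyl]-4-hydroxy-2,3-bis(hydroxymethyl)butylidene}-2-methoxycyclohexa-2,5-dien-1-one (not isolated) | OC[C@H](C=C1C=CC(=O)C(OC)=C1)[C@@H](CO)[C@@H](O)c1ccc(O[Si](C(C)C)(C(C)C)C(C)C)c(O[Si](C(C)C)(C(C)C)C(C)C)c1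
F15 | step 9 | 4-[(2S,3R,4S)-4-{(R)-[3,4-bis(triisopropylsilyloxy)phenyl](hydroxy)methyl}-3-(hydroxymethyl)oxolan-2-yl]-2-methoxyphenol | COc1cc([C@H]2OC[C@@H]([C@@H](O)c3ccc(O[Si](C(C)C)(C(C)C)C(C)C)c(O[Si](C(C)C)(C(C)C)C(C)C)c3)[C@@H]2CO)ccc1O
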